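**Retrosynthetic overview**
1. Target 23 ⇐ furyl carbinol 22: the C13–O bond of the spiro bis-ether is formed last, by dearomative hydroalkoxylation of the furan by the 9α-hydroxyl.
2. 22 ⇐ cross-conjugated dienone 15: C8=C9 becomes 9α-OH/8α-Me (epoxidation, reductive methylation); C5=C6(OSi)–C7=O becomes 5α-H/6β-O (dissolving metal, α-face protonation).
3. Ring B of 15 ⇐ enol silane 7 + ynone 13: Michael addition (C9–C10), then aldol condensation (C5–C6).
4. Ring A (7) ⇐ cyclopentanone 5 by one-carbon ring expansion with a silyl diazoethane, which inserts C10 with its methyl; 5 ⇐ desymmetrised 2-methylcyclopentane-1,3-dione 1.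
5. Ring order: five-membered precursor → ring A → ring B → spiro tetrahydrofuran/dihydrofuran.

Assumption: bicyclic compounds are named on the labdane skeleton (C1–C20, 10β-methyl; the furan is the 15,16-epoxy-13(16),14-diene); TBS = tert-butyldimethylsilyl, "TBSO-methyl" = CH2OTBS.

**Step 1**
Reactants: 1 2-methylcyclopentane-1,3-dione
Product: 3 2-methyl-2-(TBSO-methyl)cyclopentane-1,3-dione, via hydroxymethyl dione 2 (not isolated)
Conditions: aq. HCHO (37 %), H2O, 23 °C; concentrate; then TBSCl, imidazole, DMF, 0 °C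
Reagents that add atoms: formaldehyde C=O; tert-butyldimethylsilyl chloride CC(C)(C)[Si](C)(C)Cl
Why: The acidic 2-substituted 1,3-dione adds to formaldehyde at C2 (aldol-type hydroxymethylation, no stereocentre formed) and silylation of the primary alcohol blocks retro-aldol loss of formaldehyde.

**Step 2**
Reactants: 3 2-methyl-2-(TBSO-methyl)cyclopentane-1,3-dione
Product: 4 (2S,3S)-3-hydroxy-2-methyl-2-(TBSO-methyl)cyclopentan-1-one
Conditions: (R)-2-methyl-CBS-oxazaborolidine (20 mol %), BH3·SMe2 (0.6 equiv), THF, −40 °C; aqueous work-up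
Reagents that add atoms: none
Why: Corey–Bakshi–Shibata reduction desymmetrises the prochiral dione: the catalyst selects one enantiotopic carbonyl and hydride arrives on the face of the smaller methyl group, so the carbinol (future C3) is S and cis to the silyloxymethyl arm (future C19), which also fixes the quaternary centre (future C4).

**Step 3**
Reactants: 4 (2S,3S)-3-hydroxy-2-methyl-2-(TBSO-methyl)cyclopentan-1-one
Product: 5 (2S,3S)-3-(TBSO)-2-methyl-2-(TBSO-methyl)cyclopentan-1-one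
Conditions: TBSOTf, 2,6-lutidine, CH2Cl2, −78 to 0 °C
Reagents that add atoms: tert-butyldimethylsilyl triflate CC(C)(C)[Si](C)(C)OS(=O)(=O)C(F)(F)F
Why: Standard silylation of the secondary alcohol protects it through the enolate and dissolving-metal steps.

**Step 4**
Reactants: 5 (2S,3S)-3-(TBSO)-2-methyl-2-(TBSO-methyl)cyclopentan-1-one
Product: 7 {[(5S,6S)-5-(TBSO)-2,6-dimethyl-6-(TBSO-methyl)cyclohex-1-en-1-yl]oxy}trimethylsilane, via silyl ketone 6 (not isolated)
Conditions: MeC(N2)SiMe3 (1.5 equiv), Sc(OTf)3 (10 mol %), PhMe, −78 to 23 °C; then 60 °C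
Reagents that add atoms: (1-diazoethyl)trimethylsilane C[Si](C)(C)C(C)=[N+]=[N-]
Why: In this Lewis-acid-catalysed diazoalkane–ketone homologation (Tiffeneau–Demjanov-type ring expansion) the less substituted CH2 migrates in preference to the quaternary carbon with loss of N2, and the α-silyl ketone then undergoes a 1,3-Brook shift to the single tetrasubstituted enol silane, so ring A, C10 and its methyl are installed in one operation.

**Step 5**
Reactants: 8 3-(bromomethyl)furan
Product: 9 3-(but-3-yn-1-yl)furan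
Conditions: HC≡CCH2MgBr, Et2O, −20 to 23 °C
Reagents that add atoms: propargylmagnesium bromide C#CC[Mg]Br
Why: Grignard alkylation of the reactive furylmethyl bromide by the allenyl/propargyl reagent (SE2′ coupling) gives the terminal alkyne.

**Step 6**
Reactants: 9 3-(but-3-yn-1-yl)furan; 10 (TBSO)acetaldehyde
Product: 12 rac-1-(TBSO)-6-(furan-3-yl)hex-3-yn-2-ol, via alkynyllithium 11 (not isolated)
Conditions: n-BuLi, THF, −78 °C; then 10; aq. NH4Cl
Reagents that add atoms: none
Why: Alkynyllithium 1,2-addition to the aldehyde; the carbinol centre is racemic and is oxidised away in the next step.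

**Step 7**
Reactants: 12 rac-1-(TBSO)-6-(furan-3-yl)hex-3-yn-2-ol
Product: 13 1-(TBSO)-6-(furan-3-yl)hex-3-yn-2-one
Conditions: Dess–Martin periodinane, NaHCO3, CH2Cl2, 0 to 23 °C
Reagents that add atoms: none
Why: Dess–Martin oxidation of the propargylic alcohol gives the ynone without touching the furan or the silyl ether.

**Step 8**
Reactants: 7 {[(5S,6S)-5-(TBSO)-2,6-dimethyl-6-(TBSO-methyl)cyclohex-1-en-1-yl]oxy}trimethylsilane; 13 1-(TBSO)-6-(furan-3-yl)hex-3-yn-2-one
Product: 15 3β,6,19-tris(TBSO)-15,16-epoxy-17-norlabda-5,8,13(16),14-tetraen-7-one, via enedione 14 (not isolated)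
Conditions: TMSOTf (10 mol %), CH2Cl2, −78 °C; aq. NaHCO3; crude 14, KOt-Bu (20 mol %), t-BuOH–THF, 40 °C
Reagents that add atoms: none
Why: Mukaiyama–Michael addition of the enol silane to the silyl-activated ynone forms C9–C10 on the face anti to the axial silyloxymethyl group (C10 methyl ends β, cis to C19), and base-mediated intramolecular aldol condensation of the α-silyloxy ketone onto the C5 carbonyl (Robinson-type annulation) closes ring B.

**Step 9**
Reactants: 15 3β,6,19-tris(TBSO)-15,16-epoxy-17-norlabda-5,8,13(16),14-tetraen-7-one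
Product: 16 3β,6,19-tris(TBSO)-8α,9α:15,16-diepoxy-17-norlabda-5,13(16),14-trien-7-one
Conditions: t-BuOOH (decane), DBU, CH2Cl2, 0 to 23 °C
Reagents that add atoms: tert-butyl hydroperoxide CC(C)(C)OO
Why: Weitz–Scheffer nucleophilic epoxidation attacks only the electron-poor C8=C9 bond (C5=C6 is a silyl enol ether with a fully substituted β-carbon) from the α-face anti to the C10 methyl, as in steroidal 1,4-dien-3-ones, and so sets the 9α-oxygen.

**Step 10**
Reactants: 16 3β,6,19-tris(TBSO)-8α,9α:15,16-diepoxy-17-norlabda-5,13(16),14-trien-7-one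
Product: 18 3β,6,19-tris(TBSO)-15,16-epoxy-9α-hydroxy-8βH-labda-5,13(16),14-trien-7-one, via dilithium enolate alkoxide 17 (not isolated)
Conditions: Li (2.5 equiv), NH3–THF, −78 °C; MeI; NH4Cl
Reagents that add atoms: iodomethane CI
Why: Dissolving-metal reductive opening of the α,β-epoxy ketone cleaves C8–O to the 9α-alkoxide/C7–C8 enolate, which is C-methylated at C8 on the α-face away from the C10 methyl (reductive alkylation of an epoxy ketone), giving the equatorial 8α-methyl that is also the thermodynamic epimer.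

**Step 11**
Reactants: 18 3β,6,19-tris(TBSO)-15,16-epoxy-9α-hydroxy-8βH-labda-5,13(16),14-trien-7-one
Product: 20 3β,6β,19-tris(TBSO)-15,16-epoxy-9α-hydroxy-5αH,8βH-labda-13(16),14-dien-7-one, via dilithium enolate 19 (not isolated)
Conditions: Li (2.2 equiv), t-BuOH (1 equiv), NH3–THF, −78 °C; isoprene; solid NH4Cl, −78 °C
Reagents that add atoms: none
Why: Dissolving-metal (Birch-type) conjugate reduction protonates C5 axially to the trans-decalin (5α-H) and leaves the regiodefined C6–C7 enolate, whose kinetic protonation occurs on the open α-face (the β-face is blocked by the syn-axial C10 methyl and C19 arm), placing the C6 silyloxy group β.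

**Step 12**
Reactants: 20 3β,6β,19-tris(TBSO)-15,16-epoxy-9α-hydroxy-5αH,8βH-labda-13(16),14-dien-7-one
Product: 21 15,16-epoxy-3β,6β,9α,19-tetrahydroxylabda-13(16),14-dien-7-one
Conditions: HF·pyridine, pyridine, THF, 0 to 23 °C
Reagents that add atoms: none
Why: Buffered fluoride desilylation removes the three silyl ethers without base, so the α-ketol is not epimerised and the furan and β-hydroxy ketone survive.

**Step 13**
Reactants: 21 15,16-epoxy-3β,6β,9α,19-tetrahydroxylabda-13(16),14-dien-7-one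
Product: 22 3β,19-diacetoxy-15,16-epoxy-6β,9α-dihydroxylabda-13(16),14-dien-7-one
Conditions: Ac2O (2.5 equiv), pyridine, CH2Cl2, 0 °C
Reagents that add atoms: acetic anhydride CC(=O)OC(C)=O
Why: Selective acylation takes the primary C19 and equatorial C3 hydroxyls, while the 6β-hydroxyl (flanked by two syn-axial groups) and the tertiary 9α-hydroxyl do not react.

**Step 14**
Reactants: 22 3β,19-diacetoxy-15,16-epoxy-6β,9α-dihydroxylabda-13(16),14-dien-7-one
Product: 23 (13R)-3β,19-diacetoxy-9α,13:15,16-diepoxy-6β-hydroxylabd-14-en-7-one (CNP0317137.1)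
Conditions: Co(C36H52N2O2) [divalent cobalt complex of (S,S)-N,N′-bis(3,5-di-tert-butylsalicylidene)cyclohexane-1,2-diamine, 5 mol %], N-fluoro-2,4,6-trimethylpyridinium triflate (1.2 equiv), PhSiH3 (1.2 equiv), 2,4,6-collidine (1 equiv), PhCF3, 0 °C
Reagents that add atoms: none
Why: Proposed new method: a trivalent cobalt hydride (from the fluoro complex and PhSiH3) transfers a hydrogen atom to C16, the furan α-carbon next to the substituent, giving the tertiary oxygen-conjugated allyl radical at C13; capture and one-electron oxidation to a tetravalent alkylcobalt (allyl-cation equivalent) is followed by 5-exo attack of the 9α-hydroxyl at C13, with the chiral salen ligand directing the face (13R; which ligand enantiomer is matched is a prediction to be checked, the 13-epimer being separable), so the furan is dearomatised irreversibly and without acid to the spiro tetrahydrofuran–2,3-dihydrofuran; the closest known reaction is the cobalt-salen hydrogen-atom-transfer/radical-polar crossover hydroalkoxylation of unactivated alkenes, not yet shown on a furan C=C bond.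

**Compound list**
1 | 2-methylcyclopentane-1,3-dione | CC1C(=O)CCC1=O | starting material
2 | 2-(hydroxymethyl)-2-methylcyclopentane-1,3-dione | CC1(CO)C(=O)CCC1=O | intermediate
3 | 2-methyl-2-(TBSO-methyl)cyclopentane-1,3-dione | CC1(CO[Si](C)(C)C(C)(C)C)C(=O)CCC1=O | intermediate
4 | (2S,3S)-3-hydroxy-2-methyl-2-(TBSO-methyl)cyclopentan-1-one | CC(C)(C)[Si](C)(C)OC[C@@]1(C)[C@@H](O)CCC1=O | intermediate
5 | (2S,3S)-3-(TBSO)-2-methyl-2-(TBSO-methyl)cyclopentan-1-one | CC(C)(C)[Si](C)(C)OC[C@@]1(C)[C@@H](O[Si](C)(C)C(C)(C)C)CCC1=O | intermediate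
6 | (2S,3S)-3-(TBSO)-2,6-dimethyl-2-(TBSO-methyl)-6-(trimethylsilyl)cyclohexan-1-one (C6 epimers) | CC(C)(C)[Si](C)(C)OC[C@@]1(C)[C@@H](O[Si](C)(C)C(C)(C)C)CCC(C)([Si](C)(C)C)C1=O | intermediate
7 | {[(5S,6S)-5-(TBSO)-2,6-dimethyl-6-(TBSO-methyl)cyclohex-1-en-1-yl]oxy}trimethylsilane | CC(C)(C)[Si](C)(C)OC[C@@]1(C)[C@@H](O[Si](C)(C)C(C)(C)C)CCC(C)=C1O[Si](C)(C)C | intermediate
8 | 3-(bromomethyl)furan | BrCc1ccoc1 | starting material
9 | 3-(but-3-yn-1-yl)furan | C#CCCc1ccoc1 | intermediate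
10 | (TBSO)acetaldehyde, {[tert-butyl(dimethyl)silyl]oxy}acetaldehyde | CC(C)(C)[Si](C)(C)OCC=O | starting material
11 | [4-(furan-3-yl)but-1-yn-1-yl]lithium | [Li]C#CCCc1ccoc1 | intermediate
12 | rac-1-(TBSO)-6-(furan-3-yl)hex-3-yn-2-ol | CC(C)(C)[Si](C)(C)OCC(O)C#CCCc1ccoc1 | intermediate
13 | 1-(TBSO)-6-(furan-3-yl)hex-3-yn-2-one | CC(C)(C)[Si](C)(C)OCC(=O)C#CCCc1ccoc1 | intermediate
14 | (2S,3S,6R)-3-(TBSO)-6-[1-(TBSO)-6-(furan-3-yl)-2-oxohex-3-en-4-yl]-2,6-dimethyl-2-(TBSO-methyl)cyclohexan-1-one (E/Z mixture) | CC(C)(C)[Si](C)(C)OC[C@@]1(C)[C@@H](O[Si](C)(C)C(C)(C)C)CC[C@@](C)(C1=O)C(CCc1ccoc1)=CC(=O)CO[Si](C)(C)C(C)(C)C | intermediate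
15 | 3β,6,19-tris(TBSO)-15,16-epoxy-17-norlabda-5,8,13(16),14-tetraen-7-one | CC(C)(C)[Si](C)(C)OC[C@@]1(C)[C@@H](O[Si](C)(C)C(C)(C)C)CC[C@@]2(C)C1=C(O[Si](C)(C)C(C)(C)C)C(=O)C=C2CCc3ccoc3 | intermediate
16 | 3β,6,19-tris(TBSO)-8α,9α:15,16-diepoxy-17-norlabda-5,13(16),14-trien-7-one | CC(C)(C)[Si](C)(C)OC[C@@]1(C)[C@@H](O[Si](C)(C)C(C)(C)C)CC[C@@]2(C)C1=C(O[Si](C)(C)C(C)(C)C)C(=O)[C@H]3O[C@@]23CCc4ccoc4 | intermediate
17 | dilithium 3β,6,19-tris(TBSO)-15,16-epoxy-17-norlabda-5,7,13(16),14-tetraene-7,9α-diolate | [Li+].[Li+].CC(C)(C)[Si](C)(C)OC[C@@]1(C)[C@@H](O[Si](C)(C)C(C)(C)C)CC[C@@]2(C)C1=C(O[Si](C)(C)C(C)(C)C)C([O-])=C[C@]2([O-])CCc3ccoc3 | intermediate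
18 | 3β,6,19-tris(TBSO)-15,16-epoxy-9α-hydroxy-8βH-labda-5,13(16),14-trien-7-one | CC(C)(C)[Si](C)(C)OC[C@@]1(C)[C@@H](O[Si](C)(C)C(C)(C)C)CC[C@@]2(C)C1=C(O[Si](C)(C)C(C)(C)C)C(=O)[C@@H](C)[C@]2(O)CCc3ccoc3 | intermediate
19 | dilithium 3β,6,19-tris(TBSO)-15,16-epoxy-5αH,8βH-labda-6,13(16),14-triene-7,9α-diolate | [Li+].[Li+].CC(C)(C)[Si](C)(C)OC[C@@]1(C)[C@@H](O[Si](C)(C)C(C)(C)C)CC[C@@]2(C)[C@H]1C(O[Si](C)(C)C(C)(C)C)=C([O-])[C@@H](C)[C@]2([O-])CCc3ccoc3 | intermediate
20 | 3β,6β,19-tris(TBSO)-15,16-epoxy-9α-hydroxy-5αH,8βH-labda-13(16),14-dien-7-one | CC(C)(C)[Si](C)(C)OC[C@@]1(C)[C@@H](O[Si](C)(C)C(C)(C)C)CC[C@@]2(C)[C@H]1[C@H](O[Si](C)(C)C(C)(C)C)C(=O)[C@@H](C)[C@]2(O)CCc3ccoc3 | intermediate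
21 | 15,16-epoxy-3β,6β,9α,19-tetrahydroxylabda-13(16),14-dien-7-one | OC[C@@]1(C)[C@@H](O)CC[C@@]2(C)[C@H]1[C@H](O)C(=O)[C@@H](C)[C@]2(O)CCc3ccoc3 | intermediate
22 | 3β,19-diacetoxy-15,16-epoxy-6β,9α-dihydroxylabda-13(16),14-dien-7-one | CC(=O)OC[C@@]1(C)[C@@H](OC(C)=O)CC[C@@]2(C)[C@H]1[C@H](O)C(=O)[C@@H](C)[C@]2(O)CCc3ccoc3 | intermediate
23 | (13R)-3β,19-diacetoxy-9α,13:15,16-diepoxy-6β-hydroxylabd-14-en-7-one (CNP0317137.1) | CC(=O)OC[C@@]1(C)[C@@H](OC(C)=O)CC[C@@]2(C)[C@H]1[C@H](O)C(=O)[C@@H](C)[C@]21CC[C@]2(C=COC2)O1 | target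

**Step count and risks**
Total step count: 14. Longest linear sequence: 11 (steps 1–4, then 8–14); the ynone arm is 3 steps (5–7).

The three steps most likely to fail:

Step 8. A hindered tetrasubstituted enol silane must add to a β-substituted ynone in the presence of a Lewis-acid-sensitive furan, and the aldol must close onto a ketone flanked by two quaternary carbons. Fallback, basic enolate chemistry without a Lewis acid and with an acceptor that has no acidic hydrogens: it sets out from 7 and 9. Alkyne 9 is deprotonated with n-BuLi and trapped with methyl chloroformate to give methyl 5-(furan-3-yl)pent-2-ynoate F1. MeLi cleaves 7 to the regiodefined lithium (5S,6S)-5-(TBSO)-2,6-dimethyl-6-(TBSO-methyl)cyclohex-1-en-1-olate F2, whose conjugate addition to F1 gives methyl 3-[(1R,3S,4S)-4-(TBSO)-1,3-dimethyl-2-oxo-3-(TBSO-methyl)cyclohexyl]-5-(furan-3-yl)pent-2-enoate F3. LiCH(OTBS)P(O)(OMe)2 acylates the ester to the β-keto phosphonate, dimethyl {1-(TBSO)-4-[(1R,3S,4S)-4-(TBSO)-1,3-dimethyl-2-oxo-3-(TBSO-methyl)cyclohexyl]-6-(furan-3-yl)-2-oxohex-3-en-1-yl}phosphonate F4. Its anion closes onto the C5 ketone by intramolecular Horner–Wadsworth–Emmons olefination, and the route is rejoined at 15.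

Step 11. The β-silyloxy ketone from α-face protonation is the less stable C6 epimer, so a slow or warm quench could give 6α or a mixture.

Step 14 (the proposed new step). Hydrogen-atom transfer to a furan is unproven; the enol ether product could be reduced further or revert to the furan under acid, and C13 selectivity is not assured. Fallback with known reaction types (halo-etherification, then tin hydride dehalogenation): it sets out from 22. NBS/NaHCO3 in THF at −78 °C brominates the furan at C16 and the 9α-hydroxyl closes on C13 to give (13R)-3β,19-diacetoxy-16-bromo-9α,13:15,16-diepoxy-6β-hydroxylabd-14-en-7-one F5 (C16 epimers, with the 13-epimer removed by chromatography). Bu3SnH/AIBN in benzene at 80 °C removes the bromine and the route is rejoined at 23.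

**Further compounds**
F1 | step 8 | methyl 5-(furan-3-yl)pent-2-ynoate | COC(=O)C#CCCc1ccoc1
F2 | step 8 | lithium (5S,6S)-5-(TBSO)-2,6-dimethyl-6-(TBSO-methyl)cyclohex-1-en-1-olate | [Li+].CC(C)(C)[Si](C)(C)OC[C@@]1(C)[C@@H](O[Si](C)(C)C(C)(C)C)CCC(C)=C1[O-]
F3 | step 8 | methyl 3-[(1R,3S,4S)-4-(TBSO)-1,3-dimethyl-2-oxo-3-(TBSO-methyl)cyclohexyl]-5-(furan-3-yl)pent-2-enoate (E/Z mixture) | CC(C)(C)[Si](C)(C)OC[C@@]1(C)[C@@H](O[Si](C)(C)C(C)(C)C)CC[C@@](C)(C1=O)C(CCc1ccoc1)=CC(=O)OC
F4 | step 8 | dimethyl {1-(TBSO)-4-[(1R,3S,4S)-4-(TBSO)-1,3-dimethyl-2-oxo-3-(TBSO-methyl)cyclohexyl]-6-(furan-3-yl)-2-oxohex-3-en-1-yl}phosphonate | CC(C)(C)[Si](C)(C)OC[C@@]1(C)[C@@H](O[Si](C)(C)C(C)(C)C)CC[C@@](C)(C1=O)C(CCc1ccoc1)=CC(=O)C(O[Si](C)(C)C(C)(C)C)P(=O)(OC)OC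
F5 | step 14 | (13R)-3β,19-diacetoxy-16-bromo-9α,13:15,16-diepoxy-6β-hydroxylabd-14-en-7-one (C16 epimers) | CC(=O)OC[C@@]1(C)[C@@H](OC(C)=O)CC[C@@]2(C)[C@H]1[C@H](O)C(=O)[C@@H](C)[C@]21CC[C@]2(C=COC2Br)O1
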